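**Plan** (labdane locants: C13 = ether carbon with vinyl and CH3; C8 = the other ether carbon; C9 = ring-fusion CH; C10 = quaternary C with CH3 and CH2CO2H (C1, C2); C5 = CH with C(CH3)2CO2H (C4, C3))

1. Retrosynthesis: first cut C2–C3 between the two carboxyl carbons. The two acid arms are cis on the carbocycle, the scar of a cis-fused six-membered ring A (C1–C2–C3–C4–C5–C10), carried as C2 ketone plus C3 spiro-dithiane. Then cut O–C8 and C9–C10 together, then C6–C7.
2. Enabling feature: with C2 as an enone carbonyl, C10 is its β-carbon. The E-C8=C9 alkene can reach it through C5–C6–C7 (ring B), and the C13 oxygen sits 1,5 to C8 (oxane), so one cation–olefin cascade closes both rings.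
3. Forward: ring-A sulfone (steps 1–5) and an allylic bromide from (R)-linalool (steps 6–8) are joined at C6–C7 and taken to the dithiane enone (steps 9–12). The cascade closes ring B, then the oxane (step 13). Ring A is then opened oxidatively (steps 14–15).
4. Stereochemistry: C13 comes from (R)-linalool. C5 comes from a CBS reduction relayed by a suprafacial [3,3] shift. C10, C9 and C8 are set in the cascade (cis fusion through the tether, E-alkene, chair-like anti addition).

Key step: step 13

Remark: in the target H-5 is cis to the C10 methyl group (5-epi to the manoyl oxide series), so ring A must be cis-fused while it exists; compounds 1, 3 and 10 are taken as purchasable.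

**Route**

Step 1
Reactants: 1 2,4,4-trimethylcyclohex-2-en-1-one
Product: 2 (1S)-2,4,4-trimethylcyclohex-2-en-1-ol
Conditions: (R)-2-methyl-CBS-oxazaborolidine (10 mol %), BH3·SMe2, THF, −20 °C
Reagents that add atoms: none
Why: Corey–Bakshi–Shibata reduction; the catalyst should distinguish the 2-methylalkenyl flank (large) from the CH2 flank (small) and deliver hydride to give the (S)-carbinol, which later controls C5.

Step 2
Reactants: 2 (1S)-2,4,4-trimethylcyclohex-2-en-1-ol; 3 [(4-methylphenyl)sulfonyl]acetic acid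
Product: 4 (1S)-2,4,4-trimethylcyclohex-2-en-1-yl [(4-methylphenyl)sulfonyl]acetate
Conditions: DCC, DMAP (cat.), CH2Cl2, 0 °C to rt
Reagents that add atoms: none
Why: Steglich esterification; the carbinol C–O bond is not broken, so the configuration is kept.

Step 3
Reactants: 4 (1S)-2,4,4-trimethylcyclohex-2-en-1-yl [(4-methylphenyl)sulfonyl]acetate
Product: 7 1-methyl-4-({[(1R)-2,6,6-trimethylcyclohex-2-en-1-yl]methyl}sulfonyl)benzene, via silyl ketene acetal 5 (not isolated), via rearranged silyl ester 6 (not isolated)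
Conditions: N,O-bis(trimethylsilyl)acetamide (0.2 equiv), KOAc (0.1 equiv), toluene, 110 °C
Reagents that add atoms: none
Why: decarboxylative Ireland–Claisen rearrangement of an allylic sulfonylacetate; the [3,3] shift is suprafacial on the ring, so the new C5–C6 bond forms on the face the oxygen leaves and the carbinol configuration is relayed to C5 before CO2 is lost.

Step 4
Reactants: 7 1-methyl-4-({[(1R)-2,6,6-trimethylcyclohex-2-en-1-yl]methyl}sulfonyl)benzene
Product: 8 (4R)-3,5,5-trimethyl-4-{[(4-methylphenyl)sulfonyl]methyl}cyclohex-2-en-1-one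
Conditions: Rh2(C6H10NO)4 (dirhodium tetracaprolactamate, 1 mol %), t-BuOOH (70% in water), 1,2-dichloroethane, 40 °C
Reagents that add atoms: tert-butyl hydroperoxide CC(C)(C)OO
Why: allylic C–H oxidation (tert-butylperoxyl radical chain) at the only allylic ring CH2 should give the conjugated enone (C2 carbonyl); no base is present, so the γ-hydrogen at C5 is not touched.

Step 5
Reactants: 8 (4R)-3,5,5-trimethyl-4-{[(4-methylphenyl)sulfonyl]methyl}cyclohex-2-en-1-one
Product: 9 (1RS,4R)-3,5,5-trimethyl-4-{[(4-methylphenyl)sulfonyl]methyl}cyclohex-2-en-1-ol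
Conditions: NaBH4, CeCl3·7H2O, MeOH, −78 °C
Reagents that add atoms: none
Why: Luche 1,2-reduction masks the enone for the carbanion chemistry that follows; the carbinol centre may form as both epimers because it is re-oxidised in step 11.

Step 6
Reactants: 10 (R)-linalool, (3R)-3,7-dimethylocta-1,6-dien-3-ol
Product: 11 triethyl{[(3R)-3,7-dimethylocta-1,6-dien-3-yl]oxy}silane
Conditions: Et3SiOTf, 2,6-lutidine, CH2Cl2, −78 to 0 °C
Reagents that add atoms: triethylsilyl trifluoromethanesulfonate CC[Si](CC)(CC)OS(=O)(=O)C(F)(F)F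
Why: silylation of the tertiary allylic alcohol; C13 of the target is bought with linalool, and the silyl ether both suppresses ionisation and later serves as the terminating nucleophile.

Step 7
Reactants: 11 triethyl{[(3R)-3,7-dimethylocta-1,6-dien-3-yl]oxy}silane
Product: 12 (2E,6R)-2,6-dimethyl-6-[(triethylsilyl)oxy]octa-2,7-dien-1-ol
Conditions: SeO2 (0.3 equiv), t-BuOOH, salicylic acid (cat.), CH2Cl2, rt
Reagents that add atoms: tert-butyl hydroperoxide CC(C)(C)OO
Why: selenium dioxide allylic oxidation (ene reaction, then [2,3] shift) goes to the (E)-methyl group of the trisubstituted alkene and should give the E-allylic alcohol, fixing the C8=C9 geometry.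

Step 8
Reactants: 12 (2E,6R)-2,6-dimethyl-6-[(triethylsilyl)oxy]octa-2,7-dien-1-ol
Product: 13 {[(3R,6E)-8-bromo-3,7-dimethylocta-1,6-dien-3-yl]oxy}triethylsilane
Conditions: CBr4, PPh3, CH2Cl2, −20 °C
Reagents that add atoms: carbon tetrabromide BrC(Br)(Br)Br
Why: Appel bromination of the primary allylic alcohol proceeds without allylic shift, so the E geometry is kept.

Step 9
Reactants: 9 (1RS,4R)-3,5,5-trimethyl-4-{[(4-methylphenyl)sulfonyl]methyl}cyclohex-2-en-1-ol; 13 {[(3R,6E)-8-bromo-3,7-dimethylocta-1,6-dien-3-yl]oxy}triethylsilane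
Product: 14 (1RS,4R)-4-[(1RS,3E,7R)-3,7-dimethyl-1-[(4-methylphenyl)sulfonyl]-7-[(triethylsilyl)oxy]nona-3,8-dien-1-yl]-3,5,5-trimethylcyclohex-2-en-1-ol
Conditions: n-BuLi (2.1 equiv), THF–DMPU, −78 °C; then 13, −78 to −20 °C
Reagents that add atoms: none
Why: alkylation of the α-sulfonyl carbanion (formed after the alkoxide) by the primary allylic bromide in an SN2 reaction builds C6–C7; the epimeric sulfone-bearing centre is erased in step 10.

Step 10
Reactants: 14 (as in step 9)
Product: 15 (1RS,4R)-4-[(3E,7R)-3,7-dimethyl-7-[(triethylsilyl)oxy]nona-3,8-dien-1-yl]-3,5,5-trimethylcyclohex-2-en-1-ol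
Conditions: Na(Hg) (6% Na), Na2HPO4, MeOH–THF, −20 °C
Reagents that add atoms: none
Why: reductive desulfonylation (electron transfer, loss of sulfinate, protonation); the sulfone is not allylic, so alkene position and geometry should be kept.

Step 11
Reactants: 15 (as in step 10)
Product: 16 (4R)-4-[(3E,7R)-3,7-dimethyl-7-[(triethylsilyl)oxy]nona-3,8-dien-1-yl]-3,5,5-trimethylcyclohex-2-en-1-one
Conditions: Dess–Martin periodinane, NaHCO3, CH2Cl2, 0 °C to rt
Reagents that add atoms: none
Why: Dess–Martin oxidation of the allylic alcohol returns the ring-A enone; both carbinol epimers converge.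

Step 12
Reactants: 16 (as in step 11)
Product: 17 (10S)-10-[(3E,7R)-3,7-dimethyl-7-[(triethylsilyl)oxy]nona-3,8-dien-1-yl]-9,11,11-trimethyl-1,5-dithiaspiro[5.5]undec-8-en-7-one
Conditions: LDA (2.2 equiv), THF, −78 °C; TsS(CH2)3STs, −78 to 0 °C
Reagents that add atoms: S,S'-propane-1,3-diyl bis(4-methylbenzenesulfonothioate) Cc1ccc(cc1)S(=O)(=O)SCCCSS(=O)(=O)c1ccc(C)cc1
Why: double α'-sulfenylation of the kinetic enolate at C3, the only α'-CH2 (the second C–S bond closes the dithiane intramolecularly), gives the α-keto dithiane, a masked C3 ketone; no stereocentre is made and the low temperature spares the γ-hydrogen at C5 (the descriptor changes to S only through CIP priorities).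

Step 13
Reactants: 17 (as in step 12)
Product: 18 (13R)-8α,13-epoxy-3,3-(propane-1,3-diyldisulfanediyl)-5β-labd-14-en-2-one (H-5 cis to the C10 methyl, H-9 trans to it, trans-fused oxane)
Conditions: MeAlCl2 (2.2 equiv), CH2Cl2, −78 to −40 °C; aq. NaHCO3
Reagents that add atoms: none
Why: MeAlCl2 binds the C2 carbonyl, C9 of the E-C8=C9 alkene adds to C10 (β-carbon of the ring-A enone), the tertiary C8 cation is taken by the C13 silyl ether oxygen with loss of Et3Si, and the aluminium enolate is protonated on work-up; the closest known type is the Lewis acid-promoted, enone-initiated cation–olefin cyclisation with heteroatom termination, the pattern by which labdane ethers arise in nature. Ring B closes 6-endo-trig at the alkene (exo to the enone), and the oxane closes by 6-endo capture of the C8 cation. C10 is set by the tether: the alkene can only reach the enone face that carries the C5 chain, which gives the cis ring A/ring B fusion (C10 methyl cis to H-5). C9 and C8 follow from the E-alkene in a chair-like anti addition (C11 equatorial, C8 methyl axial, oxygen equatorial, trans-fused oxane), and C13 is carried in unchanged. The selectivity the step needs is the alkene face: addition must run through the ring-A half-chair with the chain pseudo-equatorial and axial attack at C10, which puts the C10 methyl axial on the nascent ring B and cis to C11; the spiro-dithiane at C3 is meant to secure this, because in the other half-chair its axial sulfur would be 1,3-diaxial to the chain. Chemoselectivity (trisubstituted alkene before the vinyl group, Markovnikov sense) is inherent.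

Step 14
Reactants: 18 (as in step 13)
Product: 19 (13R)-8α,13-epoxy-5β-labd-14-ene-2,3-dione
Conditions: PhI(OCOCF3)2, NaHCO3, MeCN–H2O (9:1), 0 °C
Reagents that add atoms: water O
Why: oxidative dethioketalisation (sulfur activation by the iodine reagent, hydrolysis of the thionium ion) should unveil the 1,2-dione; the isolated vinyl group and the tertiary ether are inert and no stereocentre is enolisable.

Step 15
Reactants: 19 (as in step 14)
Product: 20 (13R)-8α,13-epoxy-2,3-seco-5β-labd-14-ene-2,3-dioic acid (5S,8R,9R,10S,13R), the target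
Conditions: H2O2 (30%), NaOH, MeOH–H2O, 0 °C to rt; then HCl to pH 2
Reagents that add atoms: hydrogen peroxide OO
Why: alkaline hydrogen peroxide cleavage of the 1,2-diketone (hydroperoxide addition, Baeyer–Villiger-type shift to the anhydride, hydrolysis) cuts C2–C3 and gives both carboxylic acids without touching a stereocentre.

**Compound list**

1 | 2,4,4-trimethylcyclohex-2-en-1-one | CC1=CC(C)(C)CCC1=O | starting material
2 | (1S)-2,4,4-trimethylcyclohex-2-en-1-ol | CC1=CC(C)(C)CC[C@@H]1O | intermediate
3 | [(4-methylphenyl)sulfonyl]acetic acid | Cc1ccc(cc1)S(=O)(=O)CC(=O)O | starting material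
4 | (1S)-2,4,4-trimethylcyclohex-2-en-1-yl [(4-methylphenyl)sulfonyl]acetate | CC1=CC(C)(C)CC[C@@H]1OC(=O)CS(=O)(=O)c1ccc(C)cc1 | intermediate
5 | trimethylsilyl ketene acetal of 4 (alkene geometry not defined) | CC1=CC(C)(C)CC[C@@H]1OC(O[Si](C)(C)C)=CS(=O)(=O)c1ccc(C)cc1 | intermediate (not isolated)
6 | trimethylsilyl 2-[(4-methylphenyl)sulfonyl]-2-[(1R)-2,6,6-trimethylcyclohex-2-en-1-yl]acetate (epimers at the sulfonyl-bearing carbon) | C[Si](C)(C)OC(=O)C([C@H]1C(C)=CCCC1(C)C)S(=O)(=O)c1ccc(C)cc1 | intermediate (not isolated)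
7 | 1-methyl-4-({[(1R)-2,6,6-trimethylcyclohex-2-en-1-yl]methyl}sulfonyl)benzene | Cc1ccc(cc1)S(=O)(=O)C[C@H]1C(C)=CCCC1(C)C | intermediate
8 | (4R)-3,5,5-trimethyl-4-{[(4-methylphenyl)sulfonyl]methyl}cyclohex-2-en-1-one | Cc1ccc(cc1)S(=O)(=O)C[C@H]1C(C)=CC(=O)CC1(C)C | intermediate
9 | (1RS,4R)-3,5,5-trimethyl-4-{[(4-methylphenyl)sulfonyl]methyl}cyclohex-2-en-1-ol | Cc1ccc(cc1)S(=O)(=O)C[C@H]1C(C)=CC(O)CC1(C)C | intermediate
10 | (R)-linalool, (3R)-3,7-dimethylocta-1,6-dien-3-ol | C=C[C@@](O)(C)CCC=C(C)C | starting material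
11 | triethyl{[(3R)-3,7-dimethylocta-1,6-dien-3-yl]oxy}silane | C=C[C@@](O[Si](CC)(CC)CC)(C)CCC=C(C)C | intermediate
12 | (2E,6R)-2,6-dimethyl-6-[(triethylsilyl)oxy]octa-2,7-dien-1-ol | C=C[C@@](O[Si](CC)(CC)CC)(C)CC/C=C(\C)CO | intermediate
13 | {[(3R,6E)-8-bromo-3,7-dimethylocta-1,6-dien-3-yl]oxy}triethylsilane | C=C[C@@](O[Si](CC)(CC)CC)(C)CC/C=C(\C)CBr | intermediate
14 | (1RS,4R)-4-[(1RS,3E,7R)-3,7-dimethyl-1-[(4-methylphenyl)sulfonyl]-7-[(triethylsilyl)oxy]nona-3,8-dien-1-yl]-3,5,5-trimethylcyclohex-2-en-1-ol | C=C[C@@](O[Si](CC)(CC)CC)(C)CC/C=C(\C)CC([C@H]1C(C)=CC(O)CC1(C)C)S(=O)(=O)c1ccc(C)cc1 | intermediate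
15 | (1RS,4R)-4-[(3E,7R)-3,7-dimethyl-7-[(triethylsilyl)oxy]nona-3,8-dien-1-yl]-3,5,5-trimethylcyclohex-2-en-1-ol | C=C[C@@](O[Si](CC)(CC)CC)(C)CC/C=C(\C)CC[C@H]1C(C)=CC(O)CC1(C)C | intermediate
16 | (4R)-4-[(3E,7R)-3,7-dimethyl-7-[(triethylsilyl)oxy]nona-3,8-dien-1-yl]-3,5,5-trimethylcyclohex-2-en-1-one | C=C[C@@](O[Si](CC)(CC)CC)(C)CC/C=C(\C)CC[C@H]1C(C)=CC(=O)CC1(C)C | intermediate
17 | (10S)-10-[(3E,7R)-3,7-dimethyl-7-[(triethylsilyl)oxy]nona-3,8-dien-1-yl]-9,11,11-trimethyl-1,5-dithiaspiro[5.5]undec-8-en-7-one | C=C[C@@](O[Si](CC)(CC)CC)(C)CC/C=C(\C)CC[C@H]1C(C)=CC(=O)C2(SCCCS2)C1(C)C | intermediate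
18 | (13R)-8α,13-epoxy-3,3-(propane-1,3-diyldisulfanediyl)-5β-labd-14-en-2-one | C=C[C@@]1(C)CC[C@@H]2[C@@]3(C)CC(=O)C4(SCCCS4)C(C)(C)[C@H]3CC[C@@]2(C)O1 | intermediate
19 | (13R)-8α,13-epoxy-5β-labd-14-ene-2,3-dione | C=C[C@@]1(C)CC[C@@H]2[C@@]3(C)CC(=O)C(=O)C(C)(C)[C@H]3CC[C@@]2(C)O1 | intermediate
20 | (13R)-8α,13-epoxy-2,3-seco-5β-labd-14-ene-2,3-dioic acid (5S,8R,9R,10S,13R) | C=C[C@@]1(C)CC[C@@H]2[C@@](C)(CC(=O)O)[C@@H](C(C)(C)C(=O)O)CC[C@@]2(C)O1 | target

**Totals and risks**

Total step count: 15. Longest linear sequence: 12 steps (steps 1–5 and 9–15).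

Steps most likely to fail:

Step 13. The alkene may add through the other ring-A half-chair (chain pseudo-axial), which would give the tricycle epimeric at both C8 and C9, or the C8 cation may lose a proton before the ether closes. The first of these is the main uncertainty of the route; the facial preference rests on a conformational argument, not on direct precedent. The fallback sets out from 16 and comes back at 18. It fixes C8 by reagent control before any C–C bond forms. The chain alkene of 16 is epoxidised by a Shi epoxidation (L-fructose-derived ketone catalyst, KHSO5, K2CO3) to the (2S,3S)-oxirane, epoxy enone F1. The dithiane is put on as in step 12 to give epoxy dithiane F2. Removal of the silyl group (Bu4NF) and camphorsulfonic acid in CH2Cl2 then open the epoxide 6-endo at the tertiary C8 with inversion, giving hydroxy oxane F3 with C8 and C13 in place. The C9 hydroxyl is converted with 1,1'-thiocarbonyldiimidazole into thiocarbonylimidazolide F4. Bu3SnH/AIBN (Barton–McCombie-type radical generation) then gives the C9 radical, which closes ring B by 6-exo-trig conjugate addition to C10, cis to ring A through the tether and trans to the chair oxane, to give 18.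

Step 12. The second sulfenylation has to form a fully substituted carbon next to the gem-dimethyl carbon and may stop at the monosulfide, or proton transfer through the dienolate may erode C5.

Step 3. The [3,3] shift has to make a bond at a carbon flanked by the gem-dimethyl centre, so the silyl ketene acetal may be diverted to elimination or ester cleavage. The fallback sets out from 2 and comes back at 7. Alcohol 2 is alkylated (KH, Bu3SnCH2I) to stannylmethyl ether F5. Tin–lithium exchange (n-BuLi, THF, −78 °C) triggers a Still–Wittig [2,3] rearrangement with the same suprafacial relay of configuration, giving [(1R)-2,6,6-trimethylcyclohex-2-en-1-yl]methanol F6. Di-p-tolyl disulfide and PBu3 convert F6 into sulfide F7, which is oxidised ((NH4)6Mo7O24 cat., H2O2) to 7.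

Further compounds

F1 | step 13 | (4R)-4-{2-[(2S,3S)-2-methyl-3-[(3R)-3-methyl-3-[(triethylsilyl)oxy]pent-4-en-1-yl]oxiran-2-yl]ethyl}-3,5,5-trimethylcyclohex-2-en-1-one | C=C[C@@](O[Si](CC)(CC)CC)(C)CC[C@@H]1O[C@@]1(C)CC[C@H]2C(C)=CC(=O)CC2(C)C
F2 | step 13 | spiro-dithiane of F1 (1,5-dithiaspiro[5.5]undec-8-en-7-one with the same epoxy side chain) | C=C[C@@](O[Si](CC)(CC)CC)(C)CC[C@@H]1O[C@@]1(C)CC[C@H]2C(C)=CC(=O)C3(SCCCS3)C2(C)C
F3 | step 13 | 10-{2-[(2R,3S,6R)-6-ethenyl-3-hydroxy-2,6-dimethyloxan-2-yl]ethyl}-9,11,11-trimethyl-1,5-dithiaspiro[5.5]undec-8-en-7-one (ring CH as in 17) | C=C[C@@]1(C)CC[C@H](O)[C@@](C)(CC[C@H]2C(C)=CC(=O)C3(SCCCS3)C2(C)C)O1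
F4 | step 13 | O-(imidazol-1-ylthiocarbonyl) derivative of F3 at the oxane hydroxyl | C=C[C@@]1(C)CC[C@H](OC(=S)n2ccnc2)[C@@](C)(CC[C@H]3C(C)=CC(=O)C4(SCCCS4)C3(C)C)O1
F5 | step 3 | tributyl({[(1S)-2,4,4-trimethylcyclohex-2-en-1-yl]oxy}methyl)stannane | CC1=CC(C)(C)CC[C@@H]1OC[Sn](CCCC)(CCCC)CCCC
F6 | step 3 | [(1R)-2,6,6-trimethylcyclohex-2-en-1-yl]methanol | OC[C@H]1C(C)=CCCC1(C)C
F7 | step 3 | 1-methyl-4-({[(1R)-2,6,6-trimethylcyclohex-2-en-1-yl]methyl}sulfanyl)benzene | Cc1ccc(cc1)SC[C@H]1C(C)=CCCC1(C)C
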